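The data are simulated for substances that don't exist; noise was put on by code.

The catalyst turns starting material into target in a closed flask, and I follow the share of each charge that has turned.

| setting | beta | alpha | theta | delta |
|---|---|---|---|---|
| starting material | 0.400 M | 0.160 M | 0.800 M | 1.40 M |
| catalyst | 0.0400 M | 0.0400 M | 0.0400 M | 0.0400 M |
| time |  |  |  | 170 min |

| run | time / min | [target] / M |
|---|---|---|
| beta run | 24 | 0.0761 |
| beta run | 49 | 0.1364 |
| beta run | 73 | 0.1899 |
| beta run | 97 | 0.2318 |
| beta run | 120 | 0.2648 |
| beta run | 150 | 0.2985 |
| beta run | 170 | 0.3135 |
| alpha run | 24 | 0.0323 |
| alpha run | 49 | 0.0586 |
| alpha run | 73 | 0.0762 |
| alpha run | 97 | 0.0985 |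
| alpha run | 120 | 0.1119 |
| alpha run | 150 | 0.1241 |
| alpha run | 170 | 0.1306 |
| theta run | 24 | 0.1260 |
| theta run | 49 | 0.2425 |
| theta run | 73 | 0.3448 |
| theta run | 97 | 0.4237 |
| theta run | 120 | 0.4966 |
| theta run | 150 | 0.5615 |
| theta run | 170 | 0.6035 |

(each reading ± 0.002 M)

- Overall: starting material -> target, with catalyst as catalyst.
- Constant volume, constant temperature.
- Bound and free are read together.
- An order is taken over about fifteen percent of the charge, up and down.

- how the opening rate goes with [starting material] round the charge of the beta run: the exponent of the rate at two percent of starting material gone to target (one fixed amount of target, the same in the runs compared)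
- the alpha run starts with 0.240 M less of starting material than the beta run, and with no target. Compared where both hold the same amount of starting material, once fifteen percent of what the alpha run was charged with has turned into target, is the alpha run faster, slower or alike (within a tenth)?
- target in the delta run at 170 min, as a share of the starting material charged

I start from two extremes. If the rate follows what is left (pseudo-first-order), the half-time is the same for every charge. If the rate is constant, every charge gains the same amount in a given time, so the share falls in inverse proportion to the charge. The theta charge is 5.00 times the alpha charge, yet at 170 min its share reads 0.754 against 0.816 in the alpha run. The constant-rate extreme puts the theta share at 0.163. So the flask lies between the extremes, nearer the first.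

I add the two reciprocal rates. The time to reach a share is then τ times the sum of two terms: the logarithm of charge over what is left, and the share times the charge over K. Here τ is the time constant at low holdings. The last alpha and theta readings stand at the same clock, so τ drops out when I equate them. They give the crossover charge, where both terms weigh equally at small shares, as a reading: K = 1.63 M. The last alpha reading then gives τ of 95.8 min.

The order at the beta charge is K over K plus charge, so 0.803. For the delta run, a share of 0.7 takes 173 min, longer than the 170 min asked, so my estimate lies under that share. The reckoning assumes that the rate depends on what is left. Over nearly the same holdings, the alpha run's fractional loss per minute is 0.962 times the beta run's. I answer alike.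

The forecast gives 0.81, alike and 69.5%, holding that “target neither inhibits nor activates”.

The flask gives 0.84, alike and 69.5%.

    catalyst + starting material ⇌ catalyst-substrate complex, settled at all times (0.2520 M⁻¹)
    catalyst-substrate complex + catalyst → target + 2 catalyst (25.44 M⁻¹ min⁻¹)

For the delta run, the power-law fit gives 72.0% and the fit in which the loaded catalyst dies gives 69.5%. Now I put K on the beta run, which it was not reckoned from. The last beta share, 78.4% of the charge, comes out at 165 min, and it was read at 170 min.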